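## Structural features

The target, (5R,6R,7R,8S,10S) in elemane numbering, is an elemanolide. It has one cyclohexane (C5–C10) whose C6–C7 bond is trans-fused to an α-methylene-γ-butyrolactone (O6–C12, C11=C13). C10 is quaternary (β-methyl, α-vinyl C1=C2) and stands next to C5, which carries the 2-substituted acrylic acid (C4=C3, C15O2H). C6 (α-O), C7 (β-C11) and C8 (α-O-angelate) follow, so five stereocentres are contiguous and only C9 is a methylene. In the chair every substituent at C5–C8 is equatorial and the C10 methyl alone is axial. The fragile groups are the two exocyclic Michael acceptors, the (Z)-2-methylbut-2-enoate (which goes to the E isomer with acid, heat or nucleophilic catalysts) and the free acid beside a lactone. In addition, two oxygens (O6, O8) and two acyl carbons (C12, C15) could pair up into the wrong lactone. The real difficulty is twofold: a quaternary C10 in one absolute sense with a trans-1,2-dialkenyl relation to C5, and carbinol centres C6 and C8 whose hydrogens lie on the β face, syn to the axial methyl, which is the face hydride reagents avoid. The key step exploits the fact that C2=C1–C10–C5–C4=C3 is a hexa-1,5-diene. Joining C1 to C4 and C2 to C3 turns it into a bicyclo[2.2.0]hexane on the C5–C10 bond, which an enone–cyclobutene photocycloaddition builds and heat takes apart again.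

## Logic of the disconnections

**25 ⇒ 24 ⇒ 21 + 22.** The O–C(CH3)3 bond of the C15 ester and the O8–acyl bond are cut last. The free acid and the isomerisable Z-enoate then appear only at the very end. This demands an acid-labile ester that survives everything else and an acylation that does not touch the two Michael acceptors.

**21 ⇒ 20 ⇒ 18 ⇒ 17.** Both exocyclic methylenes are traced to β-dimethylamino carbonyl units: C11=C13 by cutting C11–C13 (Mannich retron), C4=C3 by adding an amine across it. While the amines are in place the molecule has no Michael acceptor, and one exhaustive methylation/elimination releases both alkenes together. The demand is a selective lactone enolate and a clean double β-elimination.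

**17 ⇒ 15.** The lactone bond O6–C12 and the C6–H bond are cut, giving a C6 ketone. The ketone must exist after ring fragmentation because C5 can only be inverted through it. Its reduction must deliver hydrogen to the β face, syn to the axial methyl, so a thermodynamically controlled electron-transfer reduction is required, which in turn requires the acrylate to be masked. C12 is a methyl ester and C15 a tert-butyl ester so that O6 closes onto C12 only. O8 is still protected at this point so that it cannot compete for C12.

**15 ⇒ 13.** The C3–N bond is cut and C5 is returned to its kinetic (cis) configuration. In the forward direction amine addition removes the β,γ-unsaturation that could otherwise migrate into conjugation with C6=O, and base then equilibrates C5 and C7 to the all-equatorial arrangement.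

**13 ⇒ 11 (through 12).** C1–C4 and C2–C3 are reconnected, turning vinyl and acrylate into a bicyclo[2.2.0]hexane. This removes both alkenes and the Michael acceptor from all enolate and oxidation chemistry. The forward fragmentation is not a simple double bond scission. The intermediate 1,4-diyl can also open C5–C10 to the ten-membered dienone 12, whose Cope rearrangement re-forms C5 and C10. The heating is therefore placed after C7 and C8 carry a trans-diequatorial pair of substituents, which holds the chair through which C10 is returned in its original sense. Heating the bare photoadduct would risk racemisation by ring inversion of an unanchored dienone.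

**11 ⇒ 10 ⇒ 9 ⇒ 8 ⇒ 7.** O8 is traced to silicon (C–Si to C–O with retention), C7–C11 is cut (enolate alkylation) and the C8–Si bond is cut (conjugate silylation). Silicon is a hydroxyl surrogate that cannot be eliminated from the C7 enolate. It is oxidised on the tricycle because the oxidation needs electrophilic reagents that no alkene would survive. The α face at C8 is not reliably preferred by the substrate (angular methyl on β, cyclobutane C1–H on α), so the face is assigned to a chiral catalyst.

**7 ⇒ 6.** The C7=C8 double bond is removed. Forward dehydrogenation can only go towards C7–C8 because C4 carries no hydrogen.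

**6 ⇒ 4 + 5.** C10–C1 and C5–C4 are cut (the key step). Two achiral, simple components result. 6 carries the target configuration at C10 and the opposite one at C5, which is expected from the cis ring fusion and is corrected in step 11. The step must give head-to-head regiochemistry and one enantiomer. The alkene partner stays a tert-butyl ester because its hindered carbonyl competes least for a Lewis acid, cannot be attacked by the C7 enolate later, and leaves at the end without base.

**4 ⇒ 3 ⇒ 2 ⇒ 1.** The ring double bond is traced to an α-bromo ester and this to the saturated acid, which is routine chemistry.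

## Other disconnections considered

**Alternative 1:** The cut is C5–C6. Forward, the open-chain aldehyde A1 (C6 formyl; C5 as the CH of a 2-methylprop-1-enyl group on quaternary C10) closes with Me2AlCl in an intramolecular carbonyl-ene reaction to cyclohexanol A2, creating the ring, C5, C6 and the C4=C3 isopropenyl group.
- In its favour: a chair transition state with equatorial substituents should give the 5β,6α-trans pair directly. On C5/C6 control it is better than the chosen plan, which needs an epimerisation (step 11) and an electron-transfer reduction (step 12).
- Against it here: A1 must already hold C7, C8 and an acyclic quaternary C10 in one absolute sense. Methyl and vinyl on C10 differ little in size, so the ene step adds no control there. C15 arrives as a methyl group that must be oxidised to the acid late, beside the vinyl group and the lactone methylene.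
- Comparison: structurally it forms one bond and two lasting stereocentres, where the chosen key step forms two bonds and the quaternary centre but sacrifices two of its four stereocentres. Mechanistically it is a closed-shell, well-precedented process and in this respect the better of the two. In step economy the gain at C5/C6 is expected to be spent on assembling A1 and on raising C15, so no net saving is foreseen.

**Alternative 2:** The cuts are C6–C7 and O6–C12. Forward, CrCl2 converts the allylic bromide of A3 into an allylchromium that adds through C7 to the C6 aldehyde (Nozaki–Hiyama–Kishi-type, cyclic transition state), and the chromium alkoxide closes onto the methyl ester to give A4.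
- In its favour: cyclohexane, trans-lactone and exocyclic methylene arise in one operation. On this point it is better than steps 12–14 of the chosen plan taken together. The reagent is mild and selective for aldehydes.
- Against it here: A3 carries C5 as an epimerisable α-stereocentre of an aldehyde next to an open-chain quaternary C10. Two equivalents of a divalent chromium salt are needed. A4 has C15 as a methyl group, so an allylic oxidation to the acid must be done with the methylene lactone already present.
- Comparison: structurally it delivers more of the final functionality in its key step than the chosen plan does. Mechanistically it is equal in reliability to the later steps of the chosen plan, but its stereochemical outcome rests on centres that are hard to install in an acyclic chain. In step economy it is likely equal at best, because of the precursor synthesis and the C15 oxidation.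

**Alternative 3:** The cuts are C5–C10 and C8–C9. Forward, methacrolein A5 and the 1-amino-3-siloxydiene A6 combine under the chiral Lewis acid (salen)CrSbF6 to cyclohexene A7, fixing quaternary C10.
- In its favour: catalytic asymmetric Diels–Alder reactions of this diene class with α-substituted acroleins are established. On absolute control of C10 it is better than the chosen plan, whose enantioselective step is untried.
- Against it here: A7 carries its oxygen at C7 and nitrogen at C5, whereas the target needs carbon at C7 and oxygen at C6 and C8. The acrylate at C5, O6, C11 and O8 would all have to be introduced by relay from a centre whose two substituents differ little in size, so 1,2- and 1,3-induction should be weak.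
- Comparison: structurally its key step fixes one of five stereocentres and none of the alkenyl groups, while the chosen step lays down C10 and both alkenyl groups in latent form with C15 at the acid level. Mechanistically it is the safer step. In step economy it is expected to be clearly longer.

Key step: step 4

Remark: locants follow elemane numbering (vinyl C1=C2 on C10, acrylate C3=C4–C15 on C5, lactone carbons C11–C13); β is the ring face of the C10 methyl, α the opposite face. Which antipode of each chiral catalyst (steps 4 and 6) gives the required sense is assumed to be settled on the first run.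

Step 1
Reactants: 1 cyclobutanecarboxylic acid
Product: 2 tert-butyl cyclobutanecarboxylate
Conditions: isobutene, H2SO4 (cat.), CH2Cl2, −78 °C → rt, sealed vessel
Reagents that add atoms: 2-methylpropene (isobutene), C=C(C)C
Why: Acid-catalysed addition of the carboxylic acid to isobutene (tert-butyl esterification); the hindered, acid-labile ester is needed for steps 4, 7 and 17.

Step 2
Reactants: 2 tert-butyl cyclobutanecarboxylate
Product: 3 tert-butyl 1-bromocyclobutane-1-carboxylate
Conditions: LiN(i-Pr)2, THF, −78 °C; BrCCl2CCl2Br, −78 °C → rt
Reagents that add atoms: 1,2-dibromo-1,1,2,2-tetrachloroethane, BrC(Cl)(Cl)C(Cl)(Cl)Br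
Why: Ester enolate formation and electrophilic α-bromination with a positive-bromine donor; the tert-butyl ester suppresses self-condensation.

Step 3
Reactants: 3 tert-butyl 1-bromocyclobutane-1-carboxylate
Product: 4 tert-butyl cyclobut-1-ene-1-carboxylate
Conditions: KOt-Bu, THF, 0 °C → rt
Reagents that add atoms: none
Why: E2 dehydrobromination gives the conjugated, strained alkene; it should be used freshly distilled because it polymerises on standing.

Step 4
Reactants: 5 3-methylcyclohex-2-en-1-one; 4 tert-butyl cyclobut-1-ene-1-carboxylate
Product: 6 cis-anti-cis photoadduct, tert-butyl 6-methyl-10-oxotricyclo[4.4.0.0^2,5]decane-2-carboxylate (elemane numbering: C6 ketone, 10β-methyl, 5β-H, cyclobutane bonds C10–C1 and C5–C4 on the α face, C2–C3 bridge anti to the six-membered ring, ester on C4)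
Conditions: AlBr3-activated 1,3,2-oxazaborolidine from the appropriate α,α-diarylprolinol enantiomer and an arylboronic acid (50 mol %), 4 (5 equiv), hν (366 nm), CH2Cl2, −75 °C
Reagents that add atoms: none
Why: Proposed new method: enantioselective Lewis-acid-catalysed enone–alkene [2+2] photocycloaddition is the closest known reaction type (shown for cyclohex-2-enones with unfunctionalised alkenes), and the uncatalysed head-to-head addition of cyclobut-1-ene-1-carboxylates to 3-alkylcyclohex-2-enones is also known, but the combination with an ester-bearing, electron-poor alkene is untried; mechanistically the activated oxazaborolidine binds the enone oxygen, only the red-shifted complex absorbs at 366 nm, and its triplet bonds C10 to C1 of 4 to give a 1,4-diradical (ester-stabilised at C4, α-keto at C5) that closes C4–C5. The cyclobutane is therefore closed stepwise, by radical recombination after spin inversion, not by a concerted pericyclic process. C10 is set by the catalyst, whose aryl groups shield one face of the bound enone so that C1 enters on the α face. C5 follows from closure to the less strained cis 6-4 fusion (any trans-fused share would epimerise to cis with base, and C5 is corrected in step 11 in any case). C1 and C4 follow from approach of 4 with its CH2–CH2 bridge turned away from the six-membered ring, and both centres are destroyed again in step 10. The step needs head-to-head regiochemistry, which first bonding at the unsubstituted alkene carbon secures because it leaves the radical beside the ester. It also needs face selectivity, which holds only if the Lewis acid stays on the enone rather than on the hindered tert-butyl ester and if the racemic reaction of free 5 is outrun.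

Step 5
Reactants: 6 cis-anti-cis photoadduct
Product: 7 tricyclic enone (6 with a C7=C8 double bond conjugated to the C6 ketone)
Conditions: IBX, DMSO/PhF (1:2), 65 °C
Reagents that add atoms: none
Why: IBX dehydrogenation of a ketone to the enone through its enol; only the C7–C8 side can react because C4 carries no hydrogen, and 65 °C is far below the fragmentation temperature of the bicyclohexane.

Step 6
Reactants: 7 tricyclic enone
Product: 8 8α-(dimethylphenylsilyl) ketone (6 carrying PhMe2Si on C8, α face, 8S)
Conditions: CuCl (5 mol %), chiral C1-symmetric imidazolinium salt (5.5 mol %), NaOt-Bu (11 mol %), PhMe2Si–Bpin (1.2 equiv), THF, −78 °C; then H2O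
Reagents that add atoms: 2-(dimethylphenylsilyl)-4,4,5,5-tetramethyl-1,3,2-dioxaborolane, CC1(C)OB(OC1(C)C)[Si](C)(C)c1ccccc1
Why: Copper–NHC-catalysed enantioselective conjugate silyl transfer from a Si–B reagent to a cyclohex-2-enone, used here for reagent control because the two faces of C8 are only weakly and uncertainly distinguished by the substrate. The ligand antipode that places silicon on the α face is chosen and water protonates the boron enolate at C7.

Step 7
Reactants: 8 8α-(dimethylphenylsilyl) ketone
Product: 9 7β-(2-methoxy-2-oxoethyl)-8α-(dimethylphenylsilyl) ketone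
Conditions: LiN(i-Pr)2, THF, −78 °C; BrCH2CO2Me, DMPU, −78 → −30 °C
Reagents that add atoms: methyl bromoacetate, COC(=O)CBr
Why: Kinetic enolisation at the C7 methylene (the C5 methine is hindered and its enolate would be a strained alkylidenecyclobutane) and SN2 alkylation anti to the neighbouring silyl group give the 7β,8α-trans product; C7 stays epimerisable and is re-equilibrated in step 11, and the tert-butyl ester resists Claisen attack.

Step 8
Reactants: 9 7β-(2-methoxy-2-oxoethyl)-8α-(dimethylphenylsilyl) ketone
Product: 10 8α-hydroxy keto diester
Conditions: KBr, AcOOH, NaOAc, AcOH, 0 °C → rt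
Reagents that add atoms: peracetic acid, CC(=O)OO
Why: Fleming–Tamao oxidation: ipso-bromodesilylation of the phenyl group, then peroxide-induced migration of C8 from silicon to oxygen with retention. It is done at this stage because no alkene is present yet and the buffered medium spares the tert-butyl ester.

Step 9
Reactants: 10 8α-hydroxy keto diester
Product: 11 8α-(tert-butyldimethylsilyloxy) keto diester
Conditions: t-BuMe2SiCl, imidazole, DMF, rt
Reagents that add atoms: tert-butyldimethylsilyl chloride, CC(C)(C)[Si](C)(C)Cl
Why: Silyl ether formation keeps O8 from closing onto the C12 methyl ester and from dehydration on heating. The C8 silyloxy and C7 acetate groups form the trans-diequatorial pair that fixes the ring conformation in step 10.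

Step 10
Reactants: 11 8α-(tert-butyldimethylsilyloxy) keto diester
Product: 13 cis-divinyl ketone (10β-methyl-10α-vinyl-5α-[1-(tert-butoxycarbonyl)vinyl] cyclohexan-6-one with 7β-CH2CO2Me and 8α-OSiMe2t-Bu), via ten-membered dienone 12 (not isolated)
Conditions: PhMe (0.02 M), 2,6-di-tert-butyl-4-methylphenol (cat.), silanised sealed tube, 180 °C
Reagents that add atoms: none
Why: Known thermal fragmentation of enone–cyclobutene photoadducts to 1,2-divinylcyclohexanes. Homolysis of C1–C4 gives a cyclohexane-1,4-diyl that either loses C2–C3 directly or opens C5–C10 to dienone 12, whose Cope rearrangement re-forms C5–C10 and cuts C2–C3. The chair transition state with the C7 and C8 substituents equatorial should return C10 in its original sense and C5 cis.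

Step 11
Reactants: 13 cis-divinyl ketone
Product: 15 all-equatorial amino keto diester (5β side chain CH(CO2t-Bu)CH2NMe2 as a C4 epimer pair), via cis amino ester 14 (not isolated)
Conditions: Me2NH (2 M in THF, 5 equiv), MeOH, 40 °C; then DBU (0.3 equiv), rt
Reagents that add atoms: dimethylamine, CNC
Why: Aza-Michael addition masks the acrylate, so the double bond can no longer migrate into conjugation with C6=O. Base-mediated enolisation then equilibrates C5 (and C7) to the ketone with all of C5, C7 and C8 equatorial; the equatorial silyloxy group is poorly aligned for β-elimination.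

Step 12
Reactants: 15 all-equatorial amino keto diester
Product: 17 trans-fused 6α,12-lactone (8α-OSiMe2t-Bu; C3 dimethylamino; C15 tert-butyl ester), via hydroxy ester 16 (not isolated)
Conditions: SmI2, H2O, THF, 0 °C → rt; then PPTS, PhMe, 50 °C
Reagents that add atoms: none
Why: Ketyl-type electron-transfer reduction should give the thermodynamically preferred equatorial 6α-alcohol, whereas hydride would enter anti to the axial C10 methyl and give 6β. With the acrylate masked nothing can intercept the ketyl, and O6 then closes onto the C12 methyl ester rather than the tert-butyl ester.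

Step 13
Reactants: 17 trans-fused 6α,12-lactone
Product: 18 11-(dimethylaminomethyl) lactone (bis-amine; C4 and C11 epimers)
Conditions: LiN(i-Pr)2, THF, −78 °C; CH2=NMe2+ I−, −78 °C → rt
Reagents that add atoms: dimethyl(methylene)ammonium iodide, C=[N+](C)C.[I-]
Why: Mannich reaction of the lactone enolate; the C11 methylene is deprotonated in preference to the hindered C4–H of the tert-butyl ester, and no hydroxyl or Michael acceptor is present.

Step 14
Reactants: 18 11-(dimethylaminomethyl) lactone
Product: 20 8α-(tert-butyldimethylsilyloxy)elema-1,3,11(13)-trien-12,6α-olide 15-tert-butyl ester, via bis-ammonium diiodide 19 (not isolated)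
Conditions: MeI, MeOH, rt; then NaHCO3, H2O/EtOAc, rt → 40 °C
Reagents that add atoms: none
Why: Exhaustive N-methylation followed by base-induced β-elimination (Hofmann-type, E1cB) of both β-ammonio carbonyl units releases C11=C13 and C4=C3 in one operation.

Step 15
Reactants: 20 8α-silyloxy trienolide tert-butyl ester
Product: 21 8α-hydroxyelema-1,3,11(13)-trien-12,6α-olide 15-tert-butyl ester
Conditions: HF·pyridine, pyridine/THF, 0 °C → rt
Reagents that add atoms: none
Why: Fluoride cleavage of the silyl ether under weakly acidic conditions, under which neither translactonisation to O8 nor conjugate addition to the methylene lactone is expected.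

Step 16
Reactants: 21 8α-hydroxy trienolide tert-butyl ester; 22 angelic acid
Product: 24 8α-angeloyloxyelema-1,3,11(13)-trien-12,6α-olide 15-tert-butyl ester, via mixed anhydride 23 (not isolated)
Conditions: 22, 2,4,6-Cl3C6H2COCl, Et3N, PhMe, rt; then 21, 80 °C
Reagents that add atoms: none
Why: Yamaguchi-type esterification: the mixed anhydride acylates the equatorial 8α-hydroxyl at the less hindered angeloyl carbonyl. Leaving out nucleophilic amine catalysts should keep the Z double bond from isomerising to the tiglate.

Step 17
Reactants: 24 8α-angeloyloxy trienolide tert-butyl ester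
Product: 25 8α-angeloyloxyelema-1,3,11(13)-trien-12,6α-olid-15-oic acid (target)
Conditions: CF3CO2H/CH2Cl2 (1:4), 0 °C
Reagents that add atoms: none
Why: Acidolysis of the tert-butyl ester with loss of isobutene; lactone, angelate and alkenes are stable to brief cold acid.

## Compound list

1 | cyclobutanecarboxylic acid | OC(=O)C1CCC1 | starting material
2 | tert-butyl cyclobutanecarboxylate | CC(C)(C)OC(=O)C1CCC1 | intermediate
3 | tert-butyl 1-bromocyclobutane-1-carboxylate | CC(C)(C)OC(=O)C1(Br)CCC1 | intermediate
4 | tert-butyl cyclobut-1-ene-1-carboxylate | CC(C)(C)OC(=O)C1=CCC1 | intermediate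
5 | 3-methylcyclohex-2-en-1-one | CC1=CC(=O)CCC1 | starting material
6 | cis-anti-cis photoadduct, tert-butyl 6-methyl-10-oxotricyclo[4.4.0.0^2,5]decane-2-carboxylate | O=C1CCC[C@@]2(C)[C@@H]3CC[C@]3(C(=O)OC(C)(C)C)[C@@H]12 | intermediate
7 | tricyclic enone (C7=C8) | O=C1C=CC[C@@]2(C)[C@@H]3CC[C@]3(C(=O)OC(C)(C)C)[C@@H]12 | intermediate
8 | 8α-(dimethylphenylsilyl) ketone | O=C1C[C@@H]([Si](C)(C)c2ccccc2)C[C@@]3(C)[C@@H]4CC[C@]4(C(=O)OC(C)(C)C)[C@@H]13 | intermediate
9 | 7β-(2-methoxy-2-oxoethyl)-8α-(dimethylphenylsilyl) ketone | O=C1[C@H](CC(=O)OC)[C@@H]([Si](C)(C)c2ccccc2)C[C@@]3(C)[C@@H]4CC[C@]4(C(=O)OC(C)(C)C)[C@@H]13 | intermediate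
10 | 8α-hydroxy keto diester | O=C1[C@H](CC(=O)OC)[C@@H](O)C[C@@]2(C)[C@@H]3CC[C@]3(C(=O)OC(C)(C)C)[C@@H]12 | intermediate
11 | 8α-(tert-butyldimethylsilyloxy) keto diester | O=C1[C@H](CC(=O)OC)[C@@H](O[Si](C)(C)C(C)(C)C)C[C@@]2(C)[C@@H]3CC[C@]3(C(=O)OC(C)(C)C)[C@@H]12 | intermediate
12 | ten-membered dienone (cyclodeca-1(10),4-dien-6-one; ring-cis C1=C10, ring-trans C4=C5) | C/C1=C/CC/C(C(=O)OC(C)(C)C)=C/C(=O)[C@H](CC(=O)OC)[C@@H](O[Si](C)(C)C(C)(C)C)C1 | intermediate (not isolated)
13 | cis-divinyl ketone (5-epi) | C=C[C@]1(C)C[C@H](O[Si](C)(C)C(C)(C)C)[C@@H](CC(=O)OC)C(=O)[C@@H]1C(=C)C(=O)OC(C)(C)C | intermediate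
14 | cis amino ester (5-epi; C4 epimers) | C=C[C@]1(C)C[C@H](O[Si](C)(C)C(C)(C)C)[C@@H](CC(=O)OC)C(=O)[C@@H]1C(CN(C)C)C(=O)OC(C)(C)C | intermediate (not isolated)
15 | all-equatorial amino keto diester (C4 epimers) | C=C[C@]1(C)C[C@H](O[Si](C)(C)C(C)(C)C)[C@@H](CC(=O)OC)C(=O)[C@H]1C(CN(C)C)C(=O)OC(C)(C)C | intermediate
16 | 6α-hydroxy diester (C4 epimers) | C=C[C@]1(C)C[C@H](O[Si](C)(C)C(C)(C)C)[C@@H](CC(=O)OC)[C@H](O)[C@H]1C(CN(C)C)C(=O)OC(C)(C)C | intermediate (not isolated)
17 | trans-fused 6α,12-lactone (C4 epimers) | C=C[C@]1(C)C[C@H](O[Si](C)(C)C(C)(C)C)[C@H]2CC(=O)O[C@@H]2[C@H]1C(CN(C)C)C(=O)OC(C)(C)C | intermediate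
18 | 11-(dimethylaminomethyl) lactone, bis-amine (C4 and C11 epimers) | C=C[C@]1(C)C[C@H](O[Si](C)(C)C(C)(C)C)[C@H]2C(CN(C)C)C(=O)O[C@@H]2[C@H]1C(CN(C)C)C(=O)OC(C)(C)C | intermediate
19 | bis(trimethylammonium) diiodide | C=C[C@]1(C)C[C@H](O[Si](C)(C)C(C)(C)C)[C@H]2C(C[N+](C)(C)C)C(=O)O[C@@H]2[C@H]1C(C[N+](C)(C)C)C(=O)OC(C)(C)C.[I-].[I-] | intermediate (not isolated)
20 | 8α-(tert-butyldimethylsilyloxy)elema-1,3,11(13)-trien-12,6α-olide 15-tert-butyl ester | C=C[C@]1(C)C[C@H](O[Si](C)(C)C(C)(C)C)[C@H]2C(=C)C(=O)O[C@@H]2[C@H]1C(=C)C(=O)OC(C)(C)C | intermediate
21 | 8α-hydroxyelema-1,3,11(13)-trien-12,6α-olide 15-tert-butyl ester | C=C[C@]1(C)C[C@H](O)[C@H]2C(=C)C(=O)O[C@@H]2[C@H]1C(=C)C(=O)OC(C)(C)C | intermediate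
22 | angelic acid, (Z)-2-methylbut-2-enoic acid | C/C=C(/C)C(=O)O | starting material
23 | angelic 2,4,6-trichlorobenzoic anhydride | C/C=C(/C)C(=O)OC(=O)c1c(Cl)cc(Cl)cc1Cl | intermediate (not isolated)
24 | 8α-angeloyloxyelema-1,3,11(13)-trien-12,6α-olide 15-tert-butyl ester | C=C[C@]1(C)C[C@H](OC(=O)/C(C)=C\C)[C@H]2C(=C)C(=O)O[C@@H]2[C@H]1C(=C)C(=O)OC(C)(C)C | intermediate
25 | 8α-angeloyloxyelema-1,3,11(13)-trien-12,6α-olid-15-oic acid | C=C[C@]1(C)C[C@H](OC(=O)/C(C)=C\C)[C@H]2C(=C)C(=O)O[C@@H]2[C@H]1C(=C)C(=O)O | target

Total steps: 17. Longest linear sequence: 17 steps (1 to 25; 5 and 22 each enter in a single step).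

## Least certain steps

**Step 4 (key step, proposed new method).** The most likely failure is loss of face control. The Lewis acid may be diverted to the ester carbonyl of 4, or the electron-poor alkene may add too slowly to the electron-poor complexed triplet, so that the uncatalysed racemic reaction of free 5 takes over; slow Lewis-acid cleavage of the tert-butyl ester is a second risk. The fallback sets out from 4 and 5 and comes back at 6. Irradiation without any Lewis acid (350 nm, CH2Cl2, rt), the known head-to-head photocycloaddition, gives 6 as a racemate with the mirror-image photoadduct F1. Preparative chromatography on a cellulose tris(3,5-dimethylphenylcarbamate) phase then delivers 6. The loss of half the material falls on two inexpensive components.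

**Step 6.** The likely failure is poor facial selectivity in a mismatched pairing of catalyst and substrate, giving the 8β-silane, which cannot be corrected later. The fallback sets out from 7 and comes back at 8, and replaces reagent control by intramolecular delivery:
- Luche reduction (NaBH4, CeCl3·7H2O, MeOH, −20 °C) should attack C6 from the β face, away from the ester-bearing cyclobutane, to give 6α-allylic alcohol F2.
- Silylation with (HMe2Si)2NH and intramolecular hydrosilylation (Pt2[(CH2=CHSiMe2)2O]3 cat.) delivers silicon to C8 on the face of O6, giving cyclic siloxane F3.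
- PhLi (THF, −78 °C) opens the Si–O bond to hydroxy silane F4.
- Swern oxidation returns 8.

**Step 10.** Two things can go wrong. The C10/C5 configuration may be partly lost relative to C7/C8 if dienone 12 inverts its ring before the Cope rearrangement. Prolonged heating may also cause elimination of silanol from the β-silyloxy ketone or loss of isobutene. The fallback sets out from 11 and comes back at 13 and makes no new compound (F0). The fragmentation is stopped at 12 by shorter heating at about 140 °C and 12 is isolated. Its Cope rearrangement is then run as a separate, charge-accelerated step (Me2AlCl, CH2Cl2, −78 °C → 0 °C; acid-promoted Cope rearrangement of a 2-acyl-1,5-diene), where thermal side reactions and ring inversion compete less.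

**Step 12.** The likely failures are incomplete thermodynamic control, giving the axial 6β-alcohol and from it the cis-lactone, or over-reduction of an ester. The fallback sets out from 15 and comes back at 17 and replaces thermodynamic reduction by inversion:
- LiBH(s-Bu)3 (THF, −78 °C) attacks from the open α face and the 6β-alkoxide closes to cis-fused lactone F5.
- LiOH (THF/H2O) opens it to 6β-hydroxy acid F6.
- Mitsunobu lactonisation (PPh3, diisopropyl azodicarboxylate, high dilution) closes O12 onto C6 with inversion to give 17.

**Step 16.** The likely failures are isomerisation of the angelate to the tiglate, slow acylation of the flanked secondary alcohol, and conjugate addition of the amine base to the methylene lactone at 80 °C. The fallback sets out from 18 and comes back at 24. It builds the Z-enoate by olefination before the Michael acceptors exist: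
- HF·pyridine gives amino alcohol F7.
- Esterification with 2-[bis(2,2,2-trifluoroethoxy)phosphoryl]propanoic acid (N,N'-dicyclohexylcarbodiimide) gives phosphonate ester F8.
- Z-selective Horner–Wadsworth–Emmons olefination with acetaldehyde (KN(SiMe3)2, 18-crown-6, THF, −78 °C) gives angelate bis-amine F9.
- MeI, then NaHCO3, releases both methylenes and gives 24.

## Further compounds

F1 | step 4 | mirror-image photoadduct (enantiomer of 6) | O=C1CCC[C@]2(C)[C@H]3CC[C@@]3(C(=O)OC(C)(C)C)[C@H]12
F2 | step 6 | 6α-allylic alcohol | O[C@H]1C=CC[C@@]3(C)[C@@H]4CC[C@]4(C(=O)OC(C)(C)C)[C@@H]13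
F3 | step 6 | cyclic siloxane (O6–SiMe2–C8, cis-fused) | C[Si]1(C)O[C@H]2C[C@@H]1C[C@@]3(C)[C@@H]4CC[C@]4(C(=O)OC(C)(C)C)[C@@H]23
F4 | step 6 | 6α-hydroxy 8α-(dimethylphenylsilyl) ester | O[C@H]1C[C@@H]([Si](C)(C)c2ccccc2)C[C@@]3(C)[C@@H]4CC[C@]4(C(=O)OC(C)(C)C)[C@@H]13
F0 | step 10 | none | none
F5 | step 12 | cis-fused 6β,12-lactone | C=C[C@]1(C)C[C@H](O[Si](C)(C)C(C)(C)C)[C@H]2CC(=O)O[C@H]2[C@H]1C(CN(C)C)C(=O)OC(C)(C)C
F6 | step 12 | 6β-hydroxy acid | C=C[C@]1(C)C[C@H](O[Si](C)(C)C(C)(C)C)[C@@H](CC(=O)O)[C@@H](O)[C@H]1C(CN(C)C)C(=O)OC(C)(C)C
F7 | step 16 | 8α-hydroxy bis-amine lactone | C=C[C@]1(C)C[C@H](O)[C@H]2C(CN(C)C)C(=O)O[C@@H]2[C@H]1C(CN(C)C)C(=O)OC(C)(C)C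
F8 | step 16 | 8α-O-[2-(bis(2,2,2-trifluoroethoxy)phosphoryl)propanoyl] bis-amine lactone | C=C[C@]1(C)C[C@H](OC(=O)C(C)P(=O)(OCC(F)(F)F)OCC(F)(F)F)[C@H]2C(CN(C)C)C(=O)O[C@@H]2[C@H]1C(CN(C)C)C(=O)OC(C)(C)C
F9 | step 16 | 8α-angeloyloxy bis-amine lactone | C=C[C@]1(C)C[C@H](OC(=O)/C(C)=C\C)[C@H]2C(CN(C)C)C(=O)O[C@@H]2[C@H]1C(CN(C)C)C(=O)OC(C)(C)C
A1 | alternative 1 | open-chain aldehyde for the ene closure | C=C[C@](C)(C[C@H](O[Si](C)(C)C(C)(C)C)[C@@H](CC(=O)OC)C=O)C=C(C)C
A2 | alternative 1 | trans-2-isopropenylcyclohexanol hydroxy ester | C=C[C@]1(C)C[C@H](O[Si](C)(C)C(C)(C)C)[C@@H](CC(=O)OC)[C@H](O)[C@H]1C(C)=C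
A3 | alternative 2 | allylic bromide aldehyde | O=C[C@@H](C(C)=C)[C@](C)(C=C)C[C@H](O[Si](C)(C)C(C)(C)C)/C=C(\CBr)C(=O)OC
A4 | alternative 2 | 8α-(tert-butyldimethylsilyloxy)elema-1,3,11(13)-trien-12,6α-olide | C=C[C@]1(C)C[C@H](O[Si](C)(C)C(C)(C)C)[C@H]2C(=C)C(=O)O[C@@H]2[C@H]1C(C)=C
A5 | alternative 3 | methacrolein | CC(=C)C=O
A6 | alternative 3 | (E)-1-(dimethylamino)-3-(tert-butyldimethylsilyloxy)buta-1,3-diene | CN(C)/C=C/C(=C)O[Si](C)(C)C(C)(C)C
A7 | alternative 3 | 2-(dimethylamino)-1-methyl-4-(tert-butyldimethylsilyloxy)cyclohex-3-ene-1-carbaldehyde | O=C[C@]1(C)CCC(O[Si](C)(C)C(C)(C)C)=C[C@@H]1N(C)C
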